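## Retrosynthetic overview

1. Ring numbering used throughout: C1 (heptenyl), C2 (CH2OH), C3–OH and C4–OH (β face), C5 (side chain) and C6–OH (α face). The carbocycle is the only ring; it is never formed, but taken intact from 2-hydroxy-5-methoxybenzaldehyde by oxidative dearomatisation to the flat, achiral p-quinone monoketal 4.
2. Enabling feature: O3 and O6 are para and C5 lies between the carbinol carbons C4 and C6, so the ring is a reduced 2-(hydroxymethyl)-p-benzoquinone. In its monoketal (C3=O, C6(OMe)2), C5 is the β-carbon of the only unsubstituted enone arm C3(=O)–C4=C5.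
3. Key disconnection C5–CH2: a catalytic enantioselective vinylogous Mukaiyama–Michael addition of the silyl dienolate of methyl tiglate to 4. The dienolate is the complete (E)-configured side chain and acts as a nucleophilic stand-in for the C5 isoprenoid unit that biosynthesis presumably attaches to this ring carbon. The step sets C5 and leaves a C3 silyl enol ether that carries the C4 oxygenation.
4. After the key step: C4–O by Rubottom oxidation (anti to C5), C3–OH by CBS reduction, ketal to C6 enone, C1–heptenyl by α-iodination and Suzuki coupling, C6–OH by bulky-hydride reduction, then desilylation and saponification.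

Key step: step 5

Remark: α and β denote the ring faces defined in line 1; every ring SMILES keeps the atom order of the target, so the stereo-descriptors can be compared directly. TBS = tert-butyldimethylsilyl.

## Route

Step 1
Reactants: 1 2-hydroxy-5-methoxybenzaldehyde
Product: 2 2-(hydroxymethyl)-4-methoxyphenol
Conditions: NaBH4, MeOH, 0 °C
Reagents that add atoms: none
Why: Borohydride reduction of the aryl aldehyde to the benzylic alcohol; no stereocentre is involved.

Step 2
Reactants: 2 2-(hydroxymethyl)-4-methoxyphenol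
Product: 3 2-(TBSOCH2)-4-methoxyphenol
Conditions: TBSCl (1.05 equiv), imidazole, CH2Cl2, 0 °C
Reagents that add atoms: tert-butyldimethylsilyl chloride, CC(C)(C)[Si](C)(C)Cl
Why: Chemoselective O-silylation, as the primary benzylic hydroxyl reacts faster than the phenol under imidazole catalysis with one equivalent of silyl chloride.

Step 3
Reactants: 3 2-(TBSOCH2)-4-methoxyphenol
Product: 4 2-(TBSOCH2)-4,4-dimethoxycyclohexa-2,5-dien-1-one (p-quinone monoketal; C3=O, C6(OMe)2 in ring numbering)
Conditions: PhI(OAc)2, MeOH, 0 °C
Reagents that add atoms: methanol, CO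
Why: Hypervalent-iodine oxidative dearomatisation of a p-methoxyphenol, in which methanol adds at the para carbon that already bears OMe to give the quinone monoketal.

Step 4
Reactants: 5 methyl tiglate
Product: 7 (1E)-tert-butyl[(1-methoxy-2-methylbuta-1,3-dien-1-yl)oxy]dimethylsilane, via lithium dienolate 6 (not isolated)
Conditions: LDA, DMPU, THF, −78 °C; TBSCl, −78 °C → rt
Reagents that add atoms: tert-butyldimethylsilyl chloride, CC(C)(C)[Si](C)(C)Cl
Why: Kinetic γ-deprotonation of the enoate and O-silylation give the silyl ketene acetal used in vinylogous Mukaiyama chemistry; its ketene-acetal geometry is lost later.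

Step 5
Reactants: 4 p-quinone monoketal; 7 silyl dienolate
Product: 8 methyl (2E)-4-[3-(TBSO)-2-(TBSOCH2)-6,6-dimethoxycyclohexa-1,3-dien-5α-yl]-2-methylbut-2-enoate (C3 TBS enol ether)
Conditions: (R)-o-tolyl-CBS oxazaborolidine·HNTf2 (20 mol%), Ph3PO (25 mol%), toluene, −78 → −40 °C; Et3N quench
Reagents that add atoms: none
Why: Proposed new method: the cationic oxazaborolidinium binds the C3 carbonyl of the flat dienone 4, the γ-carbon of silyl dienolate 7 adds in an open transition state to C5, and silyl transfer to the C3 oxygen releases the catalyst and leaves TBS enol ether 8. The closest known reaction types are the oxazaborolidinium-catalysed enantioselective Mukaiyama–Michael addition of silyl ketene acetals to cyclic enones and the γ-selective vinylogous Mukaiyama aldol reaction of this same tiglate dienolate; copper-catalysed asymmetric organozinc additions to 4,4-dimethoxycyclohexadienones show that the β-carbon next to the ketal is open to catalyst-controlled attack. No ring is closed. The only new stereocentre, C5, is set by the catalyst, which has to shield the β-face of the C4=C5 arm so that the nucleophile enters from the α-face; the (R)-catalyst is the one predicted by the usual enone-binding model, and its antipode is to be used if the first experiment shows the opposite sense. Site selectivity (C5 rather than C1, and 1,4 rather than 1,2) comes from the substrate: C1 belongs to the enone arm whose α-carbon C2 carries the silyloxymethyl group and is the more hindered β-position, and the bulky Lewis acid blocks the carbonyl carbon. γ-Attack and the (E)-enoate should follow from the α-methyl group and the bulky ketene-acetal terminus as in the aldol series, and the amine quench keeps the ketal from ionising, which would cost methanol and rearomatise the ring.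

Step 6
Reactants: 8 C3 TBS enol ether
Product: 10 methyl (2E)-4-[4β-(TBSO)-2-(TBSOCH2)-6,6-dimethoxy-3-oxocyclohex-1-en-5α-yl]-2-methylbut-2-enoate, via silyloxy epoxide 9 (not isolated)
Conditions: mCPBA, NaHCO3, CH2Cl2, −20 °C → rt
Reagents that add atoms: meta-chloroperoxybenzoic acid, OOC(=O)c1cccc(Cl)c1
Why: Rubottom oxidation, in which the peracid epoxidises the electron-rich silyl enol ether C3=C4 (C1=C2 and the enoate are less nucleophilic) from the β-face, anti to the neighbouring C5 side chain, and 1,4-silyl migration gives the C3 ketone with C4–OTBS trans to C5.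

Step 7
Reactants: 10 α-silyloxy enone
Product: 11 methyl (2E)-4-[3β-hydroxy-4β-(TBSO)-2-(TBSOCH2)-6,6-dimethoxycyclohex-1-en-5α-yl]-2-methylbut-2-enoate
Conditions: (R)-Me-CBS (0.3 equiv), catecholborane, toluene, −78 °C
Reagents that add atoms: none
Why: CBS (Corey–Bakshi–Shibata) reduction of an α-substituted cyclic enone, where the (R)-catalyst takes the C2 alkenyl arm as the large group and delivers hydride to the α-face of C3=O, also the face anti to the α-silyloxy group, so the new C3–OH is β and cis to C4–OTBS.

Step 8
Reactants: 11 allylic alcohol ketal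
Product: 12 methyl (2E)-4-[3β-hydroxy-4β-(TBSO)-2-(TBSOCH2)-6-oxocyclohex-1-en-5α-yl]-2-methylbut-2-enoate
Conditions: PPTS (cat.), acetone/H2O, rt
Reagents that add atoms: water, O
Why: Mild acid hydrolysis of the allylic dimethyl ketal unmasks the C6 ketone as an enone with C1=C2; it is placed after the C3 reduction because a C3/C6 ene-dione bearing C5–H would tautomerise to a hydroquinone.

Step 9
Reactants: 12 C6 enone
Product: 13 methyl (2E)-4-[3β-hydroxy-1-iodo-4β-(TBSO)-2-(TBSOCH2)-6-oxocyclohex-1-en-5α-yl]-2-methylbut-2-enoate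
Conditions: I2, pyridine, DMAP (cat.), CH2Cl2, 0 °C → rt
Reagents that add atoms: iodine, II
Why: Amine-mediated α-iodination of an enone (addition–iodination–elimination) places iodine on C1, the only enone α-carbon, and pyridine is too weak a base to eliminate the C4 silyloxy group.

Step 10
Reactants: 13 α-iodoenone; 14 (E)-hept-1-en-1-ylboronic acid
Product: 15 methyl (2E)-4-[1-((E)-hept-1-enyl)-3β-hydroxy-4β-(TBSO)-2-(TBSOCH2)-6-oxocyclohex-1-en-5α-yl]-2-methylbut-2-enoate
Conditions: PdCl2(PhCN)2 (5 mol%), AsPh3, Ag2O, THF/H2O, rt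
Reagents that add atoms: none
Why: Suzuki–Miyaura coupling of an α-iodoenone with an alkenylboronic acid under silver(I) oxide promotion proceeds with retention of the (E)-geometry and avoids strong base that could eliminate the β-silyloxy ketone.

Step 11
Reactants: 15 dienone
Product: 16 methyl (2E)-4-[1-((E)-hept-1-enyl)-3β,6α-dihydroxy-4β-(TBSO)-2-(TBSOCH2)cyclohex-1-en-5α-yl]-2-methylbut-2-enoate
Conditions: L-Selectride (2.5 equiv), THF, −78 °C; H2O quench
Reagents that add atoms: none
Why: Bulky-hydride 1,2-reduction, in which the hydride approaches C6=O from the β-face, anti to the adjacent C5 side chain (equatorial attack on the half-chair with C5–R pseudo-equatorial), to give the 6α-alcohol cis to C5, while the fully substituted β-carbon C2 rules out conjugate reduction.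

Step 12
Reactants: 16 bis-silyl ether
Product: 17 pestallic acid P methyl ester
Conditions: HF·pyridine, pyridine, THF, 0 °C → rt
Reagents that add atoms: none
Why: Buffered fluoride desilylation removes both TBS ethers without ionising the allylic alcohols at C3 and C6.

Step 13
Reactants: 17 pestallic acid P methyl ester
Product: 19 pestallic acid P, via lithium carboxylate 18 (not isolated)
Conditions: LiOH, THF/MeOH/H2O, rt; then 1 M HCl to pH 4–5, 0 °C
Reagents that add atoms: lithium hydroxide, [Li+].[OH-]
Why: Saponification of the methyl enoate followed by careful acidification releases the acid while the mild pH protects the allylic alcohols.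

## Compound list

1 | 2-hydroxy-5-methoxybenzaldehyde | COc1ccc(O)c(C=O)c1 | starting material
2 | 2-(hydroxymethyl)-4-methoxyphenol | COc1ccc(O)c(CO)c1 | intermediate
3 | 2-(TBSOCH2)-4-methoxyphenol | COc1ccc(O)c(CO[Si](C)(C)C(C)(C)C)c1 | intermediate
4 | 2-(TBSOCH2)-4,4-dimethoxycyclohexa-2,5-dien-1-one | COC1(OC)C=CC(=O)C(CO[Si](C)(C)C(C)(C)C)=C1 | intermediate
5 | methyl tiglate, methyl (E)-2-methylbut-2-enoate | C/C=C(\C)C(=O)OC | starting material
6 | lithium 1-methoxy-2-methylbuta-1,3-dien-1-olate (not isolated) | CO/C([O-])=C(/C)C=C.[Li+] | intermediate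
7 | (1E)-tert-butyl[(1-methoxy-2-methylbuta-1,3-dien-1-yl)oxy]dimethylsilane | CO/C(O[Si](C)(C)C(C)(C)C)=C(/C)C=C | intermediate
8 | C3 TBS enol ether, 5α side chain | C1=C(CO[Si](C)(C)C(C)(C)C)C(O[Si](C)(C)C(C)(C)C)=C[C@H](C/C=C(\C)C(=O)OC)C1(OC)OC | intermediate
9 | 3,4β-epoxide of 8, 3α-OTBS (not isolated) | C1=C(CO[Si](C)(C)C(C)(C)C)[C@@]2(O[Si](C)(C)C(C)(C)C)O[C@H]2[C@H](C/C=C(\C)C(=O)OC)C1(OC)OC | intermediate
10 | C3 ketone, 4β-OTBS, 5α side chain, C6 dimethyl ketal | C1=C(CO[Si](C)(C)C(C)(C)C)C(=O)[C@@H](O[Si](C)(C)C(C)(C)C)[C@H](C/C=C(\C)C(=O)OC)C1(OC)OC | intermediate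
11 | 3β-alcohol, 4β-OTBS, 5α side chain, C6 dimethyl ketal | C1=C(CO[Si](C)(C)C(C)(C)C)[C@@H](O)[C@@H](O[Si](C)(C)C(C)(C)C)[C@H](C/C=C(\C)C(=O)OC)C1(OC)OC | intermediate
12 | C6 enone, 3β-OH, 4β-OTBS, 5α side chain | C1=C(CO[Si](C)(C)C(C)(C)C)[C@@H](O)[C@@H](O[Si](C)(C)C(C)(C)C)[C@H](C/C=C(\C)C(=O)OC)C1=O | intermediate
13 | 1-iodo C6 enone | IC1=C(CO[Si](C)(C)C(C)(C)C)[C@@H](O)[C@@H](O[Si](C)(C)C(C)(C)C)[C@H](C/C=C(\C)C(=O)OC)C1=O | intermediate
14 | (E)-hept-1-en-1-ylboronic acid | CCCCC/C=C/B(O)O | starting material
15 | 1-[(E)-hept-1-enyl] C6 dienone | CCCCC/C=C/C1=C(CO[Si](C)(C)C(C)(C)C)[C@@H](O)[C@@H](O[Si](C)(C)C(C)(C)C)[C@H](C/C=C(\C)C(=O)OC)C1=O | intermediate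
16 | 6α-alcohol, bis-TBS ether, methyl ester | CCCCC/C=C/C1=C(CO[Si](C)(C)C(C)(C)C)[C@@H](O)[C@@H](O[Si](C)(C)C(C)(C)C)[C@H](C/C=C(\C)C(=O)OC)[C@@H]1O | intermediate
17 | pestallic acid P methyl ester | CCCCC/C=C/C1=C(CO)[C@@H](O)[C@@H](O)[C@H](C/C=C(\C)C(=O)OC)[C@@H]1O | intermediate
18 | lithium salt of pestallic acid P (not isolated) | CCCCC/C=C/C1=C(CO)[C@@H](O)[C@@H](O)[C@H](C/C=C(\C)C(=O)[O-])[C@@H]1O.[Li+] | intermediate
19 | pestallic acid P | CCCCC/C=C/C1=C(CO)[C@@H](O)[C@@H](O)[C@H](C/C=C(\C)C(=O)O)[C@@H]1O | target

## Step count and risks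

Total step count: 13. Longest linear sequence: 12 steps (steps 1–3 and 5–13); step 4 is a one-step branch.

Steps most likely to fail:

1. Step 5 (proposed new method). What may go wrong: insufficient enantiofacial discrimination on the dienone, α- instead of γ-attack of the dienolate, or Lewis-acid ionisation of the ketal followed by loss of methanol and rearomatisation. The fallback uses known chemistry, sets out from 4 and returns at 8, and builds the side chain stepwise. A catalytic asymmetric Michael addition of dimethyl malonate to the unsubstituted enone arm of 4, using a heterobimetallic Al–Li–BINOL catalyst of the antipode that gives the 5α adduct, should give malonate adduct F1. Krapcho dealkoxycarbonylation (LiCl, wet DMSO, heat) would give the monoester F2. Kinetic enolisation at C4 with LDA and trapping with TBSCl would give the TBS enol ether F3. DIBAL at −78 °C would reduce the ester to the aldehyde F4. A Wittig reaction with methyl 2-(triphenylphosphoranylidene)propanoate should then install the (E)-enoate and deliver 8.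

2. Step 7. What may go wrong: poor facial selectivity at C3 if the substrate preference opposes the catalyst, or competing hydroboration. The fallback sets out from 10 and returns at 11, and accepts the substrate-preferred epimer and inverts it. Luche reduction (NaBH4, CeCl3, MeOH) would give the 3α-alcohol F5. Mitsunobu inversion with 4-nitrobenzoic acid, PPh3 and DIAD would give the 3β-(4-nitrobenzoate) F6. Methanolysis with K2CO3 in MeOH should then give 11.

3. Step 11. What may go wrong: hydride delivery to the wrong face of C6=O, or base-induced elimination of the C4 silyloxy group followed by aromatisation. The fallback sets out from 15 and returns at 17, and replaces steric control by hydroxyl-directed delivery. Desilylation of 15 with buffered HF·pyridine would give the triol dienone F7. Evans–Saksena reduction with Me4NBH(OAc)3 in MeCN/AcOH at −30 °C should then deliver hydride intramolecularly from the C4–OH on the β-face and give the 1,3-anti diol, which is 17.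

Further compounds
F1 | step 5 | dimethyl 2-[2-(TBSOCH2)-6,6-dimethoxy-3-oxocyclohex-1-en-5α-yl]malonate | C1=C(CO[Si](C)(C)C(C)(C)C)C(=O)C[C@H](C(C(=O)OC)C(=O)OC)C1(OC)OC
F2 | step 5 | methyl 2-[2-(TBSOCH2)-6,6-dimethoxy-3-oxocyclohex-1-en-5α-yl]acetate | C1=C(CO[Si](C)(C)C(C)(C)C)C(=O)C[C@H](CC(=O)OC)C1(OC)OC
F3 | step 5 | methyl 2-[3-(TBSO)-2-(TBSOCH2)-6,6-dimethoxycyclohexa-1,3-dien-5α-yl]acetate | C1=C(CO[Si](C)(C)C(C)(C)C)C(O[Si](C)(C)C(C)(C)C)=C[C@H](CC(=O)OC)C1(OC)OC
F4 | step 5 | 2-[3-(TBSO)-2-(TBSOCH2)-6,6-dimethoxycyclohexa-1,3-dien-5α-yl]acetaldehyde | C1=C(CO[Si](C)(C)C(C)(C)C)C(O[Si](C)(C)C(C)(C)C)=C[C@H](CC=O)C1(OC)OC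
F5 | step 7 | 3α-epimer of 11 | C1=C(CO[Si](C)(C)C(C)(C)C)[C@H](O)[C@@H](O[Si](C)(C)C(C)(C)C)[C@H](C/C=C(\C)C(=O)OC)C1(OC)OC
F6 | step 7 | 3β-(4-nitrobenzoate) of 11 | C1=C(CO[Si](C)(C)C(C)(C)C)[C@@H](OC(=O)c2ccc(cc2)[N+](=O)[O-])[C@@H](O[Si](C)(C)C(C)(C)C)[C@H](C/C=C(\C)C(=O)OC)C1(OC)OC
F7 | step 11 | desilylated dienone, methyl (2E)-4-[1-((E)-hept-1-enyl)-3β,4β-dihydroxy-2-(hydroxymethyl)-6-oxocyclohex-1-en-5α-yl]-2-methylbut-2-enoate | CCCCC/C=C/C1=C(CO)[C@@H](O)[C@@H](O)[C@H](C/C=C(\C)C(=O)OC)C1=O
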